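**Retrosynthetic overview**
- The route rests on one feature. A cyclopentenone ring (C1–C5: C3 ketone, methyl-bearing C4=C5 alkene, C1 methine) is fused along C1–C5 to the seven-membered ring (C1, C10, C9, C8, C7, C6, C5), and C1 sits next to methyl-bearing C10. This array is what a 4,10-dimethyl cross-conjugated cyclohexadienone leaves behind after photorearrangement.
- Endgame: C8 angelate ⇒ C8 alcohol ⇒ C8 acetate; C10–H ⇒ 10(14)-alkene ⇒ C10 tertiary alcohol.
- Key disconnection: 8,11-diacetoxy-10-hydroxyguai-4-en-3-one ⇒ 8,11-diacetoxy-10-epi-eudesma-1,4-dien-3-one (make C1–C5 and C10–O, break C5–C10).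
- Decalin: dienone ⇒ enone ⇒ cis-8,11-diol ⇒ C8 ketone with intact isopropenyl group ⇒ Robinson annulation of ethyl vinyl ketone onto a 4-silyloxydihydrocarvone ⇒ γ-oxygenated (R)-carvone.
- Ring order: ring B (bought with carvone), then ring A (Robinson annulation), then the five- and seven-membered rings together in the photochemical step.

Key step: step 12

Remark: monocyclic compounds carry carvone numbering (C1 carbonyl, C2 methyl-bearing, C4 oxygenated, C5 isopropenyl-bearing; these become C5, C10, C8 and C7) and bicyclic ones the numbering of the target; ketone 8 is written as its more stable C2 epimer, a centre that step 5 erases by enolisation.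

**Step 1**
Reactants: 1 (R)-carvone
Product: 3 (S)-trimethyl{[2-methyl-5-(prop-1-en-2-yl)cyclohexa-1,3-dien-1-yl]oxy}silane, via bromomagnesium dienolate 2 (not isolated)
Conditions: MeMgBr, FeCl3 (cat.), Et2O, −20 °C; then TMSCl, Et3N, DMPU, −20 °C to rt
Reagents that add atoms: trimethylsilyl chloride, C[Si](C)(C)Cl
Why: The iron-catalysed Grignard base (Kharasch-type reagent) deprotonates the enone under equilibrating conditions at the γ-carbon C4 and not at C6, so that O-silylation of 2 fixes the linear 1-silyloxy-1,3-diene, while the C5 stereocentre is not touched.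

**Step 2**
Reactants: 3 silyl dienol ether
Product: 5 (4S,5R)-4-hydroxy-2-methyl-5-(prop-1-en-2-yl)cyclohex-2-en-1-one (trans-4-hydroxycarvone), via silyloxy vinyl epoxide 4 (not isolated)
Conditions: mCPBA, CH2Cl2, −20 to 0 °C; then 1 M HCl, THF, 0 °C
Reagents that add atoms: 3-chloroperbenzoic acid, OOC(=O)c1cccc(Cl)c1
Why: Vinylogous Rubottom oxidation: the peracid attacks the electron-rich diene terminus C3=C4 well ahead of the isopropenyl group and on the face away from the neighbouring C5 substituent, and the silyl enol ether then pushes open epoxide 4 to the γ-hydroxy enone, which sets C4 (S) trans to the isopropenyl group.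

**Step 3**
Reactants: 5 trans-4-hydroxycarvone
Product: 6 (4S,5R)-4-(tert-butyldimethylsilyloxy)-2-methyl-5-(prop-1-en-2-yl)cyclohex-2-en-1-one
Conditions: TBSCl, imidazole, DMF, rt
Reagents that add atoms: tert-butyldimethylsilyl chloride, CC(C)(C)[Si](C)(C)Cl
Why: Standard imidazole-promoted silylation of a secondary allylic alcohol, which masks the hydroxyl group against oxa-Michael addition and alkoxide chemistry in steps 4 and 5 and changes no stereocentre.

**Step 4**
Reactants: 6 silyl ether of trans-4-hydroxycarvone
Product: 8 (2R,4S,5R)-4-(tert-butyldimethylsilyloxy)-2-methyl-5-(prop-1-en-2-yl)cyclohexan-1-one, via lithium enolate 7 (not isolated)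
Conditions: LiBH(s-Bu)3 (L-Selectride), THF, −78 °C; then H2O
Reagents that add atoms: none
Why: Trialkylborohydride conjugate reduction, reliable for carvone-type enones whose β-carbon bears only hydrogen, gives enolate 7 and leaves the isopropenyl group and the silyl ether alone; protonation puts the C2 methyl group mainly equatorial (2R), a centre of no consequence.

**Step 5**
Reactants: 8 silyloxy dihydrocarvone; 9 ethyl vinyl ketone
Product: 12 (7R,8S,10S)-8-(tert-butyldimethylsilyloxy)-10-epi-eudesma-4,11-dien-3-one, via Michael diketone 10 (not isolated), via cis-fused ketol 11 (not isolated)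
Conditions: KOH (cat.), EtOH, −10 to 0 °C; then KOH, EtOH, 60 °C
Reagents that add atoms: ethyl vinyl ketone (9), CCC(=O)C=C
Why: Robinson annulation (Michael addition, aldol closure, E1cB dehydration): the more substituted C2 enolate, in the half-chair that keeps the C4 silyloxy and C5 isopropenyl groups equatorial, takes up 9 axially through a chair-like transition state on the face cis to the isopropenyl group, so that the methyl group ends trans to it (quaternary C10, S), and ring A closes by a six-membered exo-trig aldol before water is lost.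

**Step 6**
Reactants: 12 silyl ether
Product: 13 (7R,8S,10S)-8-hydroxy-10-epi-eudesma-4,11-dien-3-one (hydroxyl trans to the isopropenyl group)
Conditions: 48% aq. HF, MeCN, 0 °C to rt
Reagents that add atoms: none
Why: Fluoride-driven cleavage of the Si–O bond under mildly acidic conditions that leave the enone and the isopropenyl group untouched; the C8–O bond and hence 8S stay as they are.

**Step 7**
Reactants: 13 trans alcohol
Product: 14 (7R,10S)-10-epi-eudesma-4,11-diene-3,8-dione
Conditions: Dess–Martin periodinane, CH2Cl2, 0 °C to rt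
Reagents that add atoms: none
Why: Dess–Martin oxidation works under near-neutral conditions at or below room temperature, so the β,γ-unsaturated C8 ketone should be obtained without epimerisation at C7 or migration of the isopropenyl double bond into conjugation.

**Step 8**
Reactants: 14 dione
Product: 15 (7R,8R,10S)-8-hydroxy-10-epi-eudesma-4,11-dien-3-one (hydroxyl cis to the isopropenyl group)
Conditions: LiBH(s-Bu)3 (1.05 equiv), THF, −78 °C; then H2O
Reagents that add atoms: none
Why: Chemo- and stereoselective ketone reduction with a bulky trialkylborohydride, the same oxidation–reduction inversion that is used on 2-isopropenylcyclohexanols: the isolated C8 ketone reacts ahead of the hindered, fully substituted enone, and hydride arrives from the equatorial side, anti to the neighbouring isopropenyl group, to give the axial 8R alcohol cis to the C7 substituent.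

**Step 9**
Reactants: 15 cis alcohol
Product: 16 (7S,8R,10S)-8,11-dihydroxy-10-epi-eudesm-4-en-3-one
Conditions: Co(acac)2 (cat.), PhSiH3, O2 (1 atm), THF, rt
Reagents that add atoms: dioxygen, O=O
Why: Mukaiyama hydration (cobalt-hydride hydrogen-atom transfer followed by capture of O2) adds H and OH in the Markovnikov sense to the 1,1-disubstituted alkene only, the tetrasubstituted enone double bond being inert to hydrogen-atom transfer, and C11 is not stereogenic.

**Step 10**
Reactants: 16 cis diol
Product: 17 (7S,8R,10S)-8,11-diacetoxy-10-epi-eudesm-4-en-3-one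
Conditions: Ac2O, DMAP, Et3N, CH2Cl2, 40 °C
Reagents that add atoms: acetic anhydride, CC(=O)OC(C)=O
Why: DMAP-catalysed acyl transfer (Steglich-type acylation) is strong enough for the tertiary C11 hydroxyl as well as for the axial C8 hydroxyl, and since no C–O bond is broken both configurations are kept.

**Step 11**
Reactants: 17 enone diacetate
Product: 18 (7S,8R,10R)-8,11-diacetoxy-10-epi-eudesma-1,4-dien-3-one
Conditions: DDQ, dioxane, reflux
Reagents that add atoms: none
Why: DDQ dehydrogenation of a 4-en-3-one in neutral dioxane proceeds by enolisation toward C2 and hydride loss from C1, which gives the cross-conjugated 1,4-dienone and not the 4,6-dienone favoured under acid catalysis; quaternary C10 blocks aromatisation and the esters are inert.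

**Step 12**
Reactants: 18 cross-conjugated dienone
Product: 20 (1S,7S,8R,10S)-8,11-diacetoxy-10-hydroxyguai-4-en-3-one, via cyclopropyl oxyallyl zwitterion 19 (not isolated)
Conditions: hν (medium-pressure Hg lamp, Pyrex), AcOH–H2O (45:55), Ar, 15–20 °C
Reagents that add atoms: water, O
Why: Excitation of the cross-conjugated dienone and bonding between its two β-carbons C1 and C5 gives the cyclopropane-bridged oxyallyl zwitterion 19; in the acidic medium its oxygen is protonated, the C4 methyl group localises the positive charge at C4 next to C5, and the C5–C10 cyclopropane bond ionises while water enters at C10 from the rear, after which ketonisation at C2 leaves the C4=C5 enone. The closest known reaction type is the photorearrangement of santonin-like 4-methyl cyclohexadienones with an angular methyl group to 10-hydroxyhydroazulenones in aqueous acetic acid. The five-membered ring closes by the transannular C1–C5 bond across ring A (ring contraction through a bicyclo[3.1.0]hexane), and the seven-membered ring is not closed by a bond of its own but grows out of ring B when the shared C5–C10 bond breaks and C1 is taken into the ring. C1 is controlled by quaternary C10: ring B can bridge C5 and C10 of the three-membered ring only with C6 and C9 on one of its faces, which forces H1 onto that face and the methyl group onto the other, so H1 ends opposite to the old angular methyl group and on the side of the C7 and C8 substituents (1S here, 1R once the C10 oxygen is gone). C10 is set by inversion in the rear-side attack of water (OH cis to H1), and this centre is removed in step 13. The step needs the hydroazulenone path to win over the 1,4-shift to a lumiketone and over C1–C10 cleavage to a spiro ketone, which the protic acid medium and the C4 methyl group respectively secure, while the Pyrex filter keeps the acetates and, largely, the product enone out of the photochemistry.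

**Step 13**
Reactants: 20 tertiary alcohol
Product: 21 (1R,7S,8R)-8,11-diacetoxyguaia-4,10(14)-dien-3-one
Conditions: SOCl2, pyridine, −20 to 0 °C
Reagents that add atoms: none
Why: Thionyl chloride–pyridine dehydration is an anti E2 elimination of the activated tertiary alcohol, and because H1 is syn to the C10–O bond it cannot be the proton lost, so the always accessible methyl protons should give the exocyclic alkene with C1 intact.

**Step 14**
Reactants: 21 exocyclic alkene
Product: 22 (1R,7S,8R,10S)-8,11-diacetoxyguai-4-en-3-one
Conditions: H2 (1 atm), RhCl(PPh3)3 (cat.), benzene–EtOH, rt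
Reagents that add atoms: none
Why: Homogeneous hydrogenation with RhCl(PPh3)3 reduces the unhindered 1,1-disubstituted alkene, leaves the tetrasubstituted enone alone and does not shift the double bond toward C1; the catalyst binds the face opposite to the C7 side chain and the C8 acetate, so hydrogen reaches C10 from there and the methyl group ends on the side of those groups (10S).

**Step 15**
Reactants: 22 diacetate
Product: 23 (1R,7S,8R,10S)-11-acetoxy-8-hydroxyguai-4-en-3-one
Conditions: K2CO3 (cat.), MeOH, 0 °C
Reagents that add atoms: none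
Why: Base-catalysed transesterification (Zemplén-type methanolysis) takes the secondary C8 acetate much faster than the tertiary C11 acetate, and low temperature with an early stop limits acetyl migration from O11 to O8 and enolisation toward C1.

**Step 16**
Reactants: 23 C8 alcohol; 24 angelic acid
Product: 26 torilin, via angelic 2,4,6-trichlorobenzoic anhydride 25 (not isolated)
Conditions: 24, 2,4,6-Cl3C6H2COCl, Et3N, toluene, rt; then 23, 80 °C
Reagents that add atoms: angelic acid (24), C/C=C(/C)C(=O)O
Why: Yamaguchi-type mixed-anhydride esterification run without a nucleophilic catalyst: the alcohol attacks the open angeloyl carbonyl of 25 because the two ortho chlorines block the aroyl carbonyl, the absence of DMAP avoids the addition–elimination that would turn the Z ester into the E ester, and the C8–O bond is not broken, so 8R is kept.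

**Compound list**
1 | (R)-carvone | CC1=CC[C@H](CC1=O)C(C)=C | starting material
2 | bromomagnesium (S)-2-methyl-5-(prop-1-en-2-yl)cyclohexa-1,3-dien-1-olate | C1=CC(C)=C(O[Mg]Br)C[C@@H]1C(C)=C | intermediate (not isolated)
3 | (S)-trimethyl{[2-methyl-5-(prop-1-en-2-yl)cyclohexa-1,3-dien-1-yl]oxy}silane | C1=CC(C)=C(O[Si](C)(C)C)C[C@@H]1C(C)=C | intermediate
4 | 3,4-epoxide of 3, oxygen anti to the isopropenyl group | CC(=C)[C@H]1CC(O[Si](C)(C)C)=C(C)[C@@H]2O[C@H]12 | intermediate (not isolated)
5 | (4S,5R)-4-hydroxy-2-methyl-5-(prop-1-en-2-yl)cyclohex-2-en-1-one | O[C@H]1C=C(C)C(=O)C[C@@H]1C(C)=C | intermediate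
6 | (4S,5R)-4-(tert-butyldimethylsilyloxy)-2-methyl-5-(prop-1-en-2-yl)cyclohex-2-en-1-one | CC(C)(C)[Si](C)(C)O[C@H]1C=C(C)C(=O)C[C@@H]1C(C)=C | intermediate
7 | lithium C1–C2 enolate from 6 | CC(C)(C)[Si](C)(C)O[C@H]1CC(C)=C(O[Li])C[C@@H]1C(C)=C | intermediate (not isolated)
8 | (2R,4S,5R)-4-(tert-butyldimethylsilyloxy)-2-methyl-5-(prop-1-en-2-yl)cyclohexan-1-one | CC(C)(C)[Si](C)(C)O[C@H]1C[C@@H](C)C(=O)C[C@@H]1C(C)=C | intermediate
9 | ethyl vinyl ketone (pent-1-en-3-one) | CCC(=O)C=C | starting material
10 | (2S,4S,5R)-4-(tert-butyldimethylsilyloxy)-2-methyl-2-(3-oxopentyl)-5-(prop-1-en-2-yl)cyclohexan-1-one | CC(C)(C)[Si](C)(C)O[C@H]1C[C@](C)(CCC(=O)CC)C(=O)C[C@@H]1C(C)=C | intermediate (not isolated)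
11 | cis-fused ketol, 8-(tert-butyldimethylsilyloxy)-5-hydroxy-10-epi-eudesm-11-en-3-one (5-OH on the face of the C10 methyl group, C4 methyl group equatorial) | CC(C)(C)[Si](C)(C)O[C@H]1C[C@]2(C)CCC(=O)[C@H](C)[C@]2(O)C[C@@H]1C(C)=C | intermediate (not isolated)
12 | (7R,8S,10S)-8-(tert-butyldimethylsilyloxy)-10-epi-eudesma-4,11-dien-3-one | CC(C)(C)[Si](C)(C)O[C@H]1C[C@]2(C)CCC(=O)C(C)=C2C[C@@H]1C(C)=C | intermediate
13 | (7R,8S,10S)-8-hydroxy-10-epi-eudesma-4,11-dien-3-one | O[C@H]1C[C@]2(C)CCC(=O)C(C)=C2C[C@@H]1C(C)=C | intermediate
14 | (7R,10S)-10-epi-eudesma-4,11-diene-3,8-dione | O=C1C[C@]2(C)CCC(=O)C(C)=C2C[C@@H]1C(C)=C | intermediate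
15 | (7R,8R,10S)-8-hydroxy-10-epi-eudesma-4,11-dien-3-one | O[C@@H]1C[C@]2(C)CCC(=O)C(C)=C2C[C@@H]1C(C)=C | intermediate
16 | (7S,8R,10S)-8,11-dihydroxy-10-epi-eudesm-4-en-3-one | O[C@@H]1C[C@]2(C)CCC(=O)C(C)=C2C[C@@H]1C(C)(C)O | intermediate
17 | (7S,8R,10S)-8,11-diacetoxy-10-epi-eudesm-4-en-3-one | CC(=O)O[C@@H]1C[C@]2(C)CCC(=O)C(C)=C2C[C@@H]1C(C)(C)OC(C)=O | intermediate
18 | (7S,8R,10R)-8,11-diacetoxy-10-epi-eudesma-1,4-dien-3-one | CC(=O)O[C@@H]1C[C@]2(C)C=CC(=O)C(C)=C2C[C@@H]1C(C)(C)OC(C)=O | intermediate
19 | zwitterion with a C1–C5–C10 cyclopropane and a C2–C3(O)–C4 oxyallyl unit | CC(=O)O[C@@H]1C[C@]2(C)[C@H]3C=C([O-])[C+](C)[C@@]23C[C@@H]1C(C)(C)OC(C)=O | intermediate (not isolated)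
20 | (1S,7S,8R,10S)-8,11-diacetoxy-10-hydroxyguai-4-en-3-one | CC(=O)O[C@@H]1C[C@](C)(O)[C@H]2CC(=O)C(C)=C2C[C@@H]1C(C)(C)OC(C)=O | intermediate
21 | (1R,7S,8R)-8,11-diacetoxyguaia-4,10(14)-dien-3-one | CC(=O)O[C@@H]1CC(=C)[C@H]2CC(=O)C(C)=C2C[C@@H]1C(C)(C)OC(C)=O | intermediate
22 | (1R,7S,8R,10S)-8,11-diacetoxyguai-4-en-3-one | CC(=O)O[C@@H]1C[C@H](C)[C@H]2CC(=O)C(C)=C2C[C@@H]1C(C)(C)OC(C)=O | intermediate
23 | (1R,7S,8R,10S)-11-acetoxy-8-hydroxyguai-4-en-3-one | O[C@@H]1C[C@H](C)[C@H]2CC(=O)C(C)=C2C[C@@H]1C(C)(C)OC(C)=O | intermediate
24 | angelic acid, (Z)-2-methylbut-2-enoic acid | C/C=C(/C)C(=O)O | starting material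
25 | angelic 2,4,6-trichlorobenzoic anhydride | C/C=C(/C)C(=O)OC(=O)c1c(Cl)cc(Cl)cc1Cl | intermediate (not isolated)
26 | torilin, (1R,7S,8R,10S)-11-acetoxy-8-angeloyloxyguai-4-en-3-one | C/C=C(/C)C(=O)O[C@@H]1C[C@H](C)[C@H]2CC(=O)C(C)=C2C[C@@H]1C(C)(C)OC(C)=O | target

Total step count: 16. Longest linear sequence: 16 steps, from (R)-carvone.

**Steps most likely to fail**

**Step 12.**
- The zwitterion may escape by a 1,4-shift before it is protonated, and the product enone may be consumed by further irradiation.
- The C8 acetate lies on the face from which C10 is attacked. It may take part in the opening of the cyclopropane and pass its acetyl group to O10, or it may be hydrolysed in the aqueous acid.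
- The fallback keeps the same photochemical reorganisation. It carries O8 as a non-participating silyl ether, which also removes the need for ester differentiation in the endgame. It sets out from 16 and comes back at 23.
- TBSCl and imidazole in DMF would silylate only the secondary hydroxyl group to give the 8-O-silyl 11-alcohol F1.
- Ac2O, DMAP and Et3N would give the 11-acetate F2, and DDQ in dioxane the silyloxy dienone F3.
- Irradiation in aqueous acetic acid would give the 10-hydroxyguaienone F4, SOCl2 in pyridine the 10(14)-alkene F5, and hydrogenation over RhCl(PPh3)3 the 10-methyl silyl ether F6.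
- Aqueous HF in MeCN would then release 23.

**Step 13.**
- Regiocontrol of the elimination may be lost, with the proton taken from C9 or from C1 in place of the methyl group. C1 is at risk because the enone makes its proton acidic.
- Loss from C1 would erase the stereocentre that the key step creates.
- The fallback replaces elimination and hydrogenation by a radical deoxygenation. It sets out from 20 and comes back at 22, so step 14 is bypassed as well.
- Methyl chlorooxoacetate and DMAP in CH2Cl2 would acylate the tertiary alcohol to the C10 methyl oxalate F7.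
- Bu3SnH and AIBN in refluxing toluene (Barton–McCombie type deoxygenation of a tertiary oxalate) would give the C10 radical. This radical should take hydrogen on the open face opposite to the C7 and C8 groups.
- The stannane would be kept concentrated so that hydrogen transfer outruns any closure of the radical onto C5.

**Step 15.**
- Once O8 is free, the acetyl group may migrate from the tertiary O11 to the secondary O8 and then be lost as well, so the reaction may not stop at the monoacetate.
- Prolonged base may also enolise toward C1.
- The fallback gives up the differentiation of the two acetates and builds the two esters in the order of hydroxyl reactivity. It sets out from 22 and comes back at 26.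
- K2CO3 in MeOH at room temperature for a longer time would remove both acetates to give the 8,11-diol F8.
- The mixed anhydride 25 in toluene would esterify only the secondary hydroxyl group to give the 8-angelate 11-alcohol F9.
- Ac2O, DMAP and Et3N would then acetylate the tertiary hydroxyl group to give 26.

**Further compounds**
F1 | step 12 | (7S,8R,10S)-8-(tert-butyldimethylsilyloxy)-11-hydroxy-10-epi-eudesm-4-en-3-one | CC(C)(C)[Si](C)(C)O[C@@H]1C[C@]2(C)CCC(=O)C(C)=C2C[C@@H]1C(C)(C)O
F2 | step 12 | (7S,8R,10S)-11-acetoxy-8-(tert-butyldimethylsilyloxy)-10-epi-eudesm-4-en-3-one | CC(C)(C)[Si](C)(C)O[C@@H]1C[C@]2(C)CCC(=O)C(C)=C2C[C@@H]1C(C)(C)OC(C)=O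
F3 | step 12 | (7S,8R,10R)-11-acetoxy-8-(tert-butyldimethylsilyloxy)-10-epi-eudesma-1,4-dien-3-one | CC(C)(C)[Si](C)(C)O[C@@H]1C[C@]2(C)C=CC(=O)C(C)=C2C[C@@H]1C(C)(C)OC(C)=O
F4 | step 12 | (1S,7S,8R,10S)-11-acetoxy-8-(tert-butyldimethylsilyloxy)-10-hydroxyguai-4-en-3-one | CC(C)(C)[Si](C)(C)O[C@@H]1C[C@](C)(O)[C@H]2CC(=O)C(C)=C2C[C@@H]1C(C)(C)OC(C)=O
F5 | step 12 | (1R,7S,8R)-11-acetoxy-8-(tert-butyldimethylsilyloxy)guaia-4,10(14)-dien-3-one | CC(C)(C)[Si](C)(C)O[C@@H]1CC(=C)[C@H]2CC(=O)C(C)=C2C[C@@H]1C(C)(C)OC(C)=O
F6 | step 12 | (1R,7S,8R,10S)-11-acetoxy-8-(tert-butyldimethylsilyloxy)guai-4-en-3-one | CC(C)(C)[Si](C)(C)O[C@@H]1C[C@H](C)[C@H]2CC(=O)C(C)=C2C[C@@H]1C(C)(C)OC(C)=O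
F7 | step 13 | C10 methyl oxalate of 20 | CC(=O)O[C@@H]1C[C@](C)(OC(=O)C(=O)OC)[C@H]2CC(=O)C(C)=C2C[C@@H]1C(C)(C)OC(C)=O
F8 | step 15 | (1R,7S,8R,10S)-8,11-dihydroxyguai-4-en-3-one | O[C@@H]1C[C@H](C)[C@H]2CC(=O)C(C)=C2C[C@@H]1C(C)(C)O
F9 | step 15 | (1R,7S,8R,10S)-8-angeloyloxy-11-hydroxyguai-4-en-3-one | C/C=C(/C)C(=O)O[C@@H]1C[C@H](C)[C@H]2CC(=O)C(C)=C2C[C@@H]1C(C)(C)O
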